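**Strategy.** Everything rests on disconnecting the C2–C3 bond of flavanone ring C. C2 is a methine bound to O1 of ring A and to electron-rich ring B; in the ring-opened precursor it is therefore a doubly activated benzylic ether CH2 lying 1,6 to C3. Placing a diazo group on C3 lets a chiral dirhodium carboxylate generate a carbene that inserts into one enantiotopic C2–H bond, closing ring C and setting (2S) in a single operation. The precursor is an α-diazoacetophenone (ring A) whose ortho oxygen carries the benzyl-protected 3-(apigenin-6-yl)-4-hydroxybenzyl group, assembled by Suzuki coupling and Mitsunobu etherification; global hydrogenolysis then releases the target.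

Key step: step 10

Numbering used: flavanone unit O1, C2–C8a, with ring B primed. "Apigenin-6-yl" is the flavone unit bonded through its C6; in "5,7,4'-tri-O-benzylapigenin-6-yl" its O5, O7 and O4' carry benzyl groups. The target is (2S).

Assumption: the sense of induction of Rh2(BSP)4 on this substrate cannot be predicted with certainty; the route is written with whichever ligand series delivers (2S), and a first run would show which of the two mirror-image complexes, each made from the corresponding proline, is needed.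

Step 1
Reactants: 1 apigenin
Product: 2 7,4'-di-O-benzylapigenin
Conditions: BnBr (2.2 equiv), K2CO3, DMF, rt to 40 °C
Reagents that add atoms: benzyl bromide, BrCc1ccccc1
Why: Williamson etherification; the C5 hydroxyl is hydrogen-bonded to the C4 carbonyl and is the least nucleophilic, so only O7 and O4' should be alkylated.

Step 2
Reactants: 2 7,4'-di-O-benzylapigenin
Product: 3 7,4'-di-O-benzyl-6-iodoapigenin
Conditions: benzyltrimethylammonium dichloroiodate (1.1 equiv), CaCO3, CH2Cl2–MeOH, rt
Reagents that add atoms: benzyltrimethylammonium dichloroiodate, C[N+](C)(C)Cc1ccccc1.Cl[I-]Cl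
Why: electrophilic aromatic iodination directed ortho to the free C5 phenol, which should favour C6 over C8 as is usual for 5-hydroxy-7-alkoxyflavones.

Step 3
Reactants: 3 7,4'-di-O-benzyl-6-iodoapigenin
Product: 4 5,7,4'-tri-O-benzyl-6-iodoapigenin
Conditions: BnBr (1.5 equiv), K2CO3, Bu4NI (cat.), DMF, 60 °C
Reagents that add atoms: benzyl bromide, BrCc1ccccc1
Why: Williamson etherification of the chelated, hindered C5 phenol, which needs heat and iodide catalysis but has no competing nucleophilic site.

Step 4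
Reactants: 5 4-(benzyloxy)-3-bromobenzaldehyde
Product: 6 4-(benzyloxy)-3-(4,4,5,5-tetramethyl-1,3,2-dioxaborolan-2-yl)benzaldehyde
Conditions: bis(pinacolato)diboron (1.2 equiv), Pd(dppf)Cl2 (3 mol %), KOAc, 1,4-dioxane, 90 °C
Reagents that add atoms: bis(pinacolato)diboron, CC1(C)OB(OC1(C)C)B1OC(C)(C)C(C)(C)O1
Why: Miyaura borylation of an aryl bromide; the weak base KOAc leaves the aldehyde and the benzyl ether untouched.

Step 5
Reactants: 4 5,7,4'-tri-O-benzyl-6-iodoapigenin; 6 4-(benzyloxy)-3-(4,4,5,5-tetramethyl-1,3,2-dioxaborolan-2-yl)benzaldehyde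
Product: 7 4-(benzyloxy)-3-(5,7,4'-tri-O-benzylapigenin-6-yl)benzaldehyde
Conditions: Pd(OAc)2 (5 mol %), SPhos (10 mol %), K3PO4, toluene–H2O, 100 °C
Reagents that add atoms: none
Why: Suzuki–Miyaura coupling; the bulky, electron-rich biarylphosphine should allow transmetalation and reductive elimination at the tri-ortho-substituted C3'–C6'' axis, which carries no configured axial stereochemistry in the target.

Step 6
Reactants: 7 4-(benzyloxy)-3-(5,7,4'-tri-O-benzylapigenin-6-yl)benzaldehyde
Product: 8 [4-(benzyloxy)-3-(5,7,4'-tri-O-benzylapigenin-6-yl)phenyl]methanol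
Conditions: NaBH4, THF–MeOH, 0 °C
Reagents that add atoms: none
Why: hydride reduction of the aldehyde; the flavone carbonyl is a vinylogous ester and should be far slower to reduce at 0 °C.

Step 7
Reactants: 9 2',4'-dihydroxy-6'-methoxyacetophenone
Product: 10 4'-(benzyloxy)-2'-hydroxy-6'-methoxyacetophenone
Conditions: BnBr (1.05 equiv), K2CO3, acetone, reflux
Reagents that add atoms: benzyl bromide, BrCc1ccccc1
Why: Williamson etherification selective for the para hydroxyl, because the ortho hydroxyl is locked in a hydrogen bond to the acetyl group.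

Step 8
Reactants: 8 [4-(benzyloxy)-3-(5,7,4'-tri-O-benzylapigenin-6-yl)phenyl]methanol; 10 4'-(benzyloxy)-2'-hydroxy-6'-methoxyacetophenone
Product: 11 1-{4-(benzyloxy)-2-methoxy-6-[4-(benzyloxy)-3-(5,7,4'-tri-O-benzylapigenin-6-yl)benzyloxy]phenyl}ethanone
Conditions: PPh3, DIAD, THF, 0 °C to rt
Reagents that add atoms: none
Why: Mitsunobu etherification; the acidic ortho-acyl phenol protonates the betaine and its phenoxide displaces the alkoxyphosphonium of the primary benzylic alcohol, forming the future O1–C2 bond under neutral conditions.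

Step 9
Reactants: 11 1-{4-(benzyloxy)-2-methoxy-6-[4-(benzyloxy)-3-(5,7,4'-tri-O-benzylapigenin-6-yl)benzyloxy]phenyl}ethanone
Product: 13 2-diazo-1-{4-(benzyloxy)-2-methoxy-6-[4-(benzyloxy)-3-(5,7,4'-tri-O-benzylapigenin-6-yl)benzyloxy]phenyl}ethanone, via α-trifluoroacetyl ketone 12 (not isolated)
Conditions: LiHMDS (1.1 equiv), THF, −78 °C; CF3CO2CH2CF3; aq. HCl work-up; then MsN3, Et3N, H2O (1 equiv), MeCN–THF, rt
Reagents that add atoms: 2,2,2-trifluoroethyl trifluoroacetate, O=C(OCC(F)(F)F)C(F)(F)F (trifluoroacetyl group of 12 only); methanesulfonyl azide, CS(=O)(=O)N=[N+]=[N-] (the two nitrogens of 13)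
Why: detrifluoroacetylative diazo transfer (Danheiser procedure); the methyl ketone is the only enolisable site, its trifluoroacetylated form is acidic enough for Regitz diazo transfer, and the trifluoroacetyl group then leaves on the sulfonamide.

Step 10
Reactants: 13 2-diazo-1-{4-(benzyloxy)-2-methoxy-6-[4-(benzyloxy)-3-(5,7,4'-tri-O-benzylapigenin-6-yl)benzyloxy]phenyl}ethanone
Product: 14 (2S)-7-(benzyloxy)-2-[4-(benzyloxy)-3-(5,7,4'-tri-O-benzylapigenin-6-yl)phenyl]-5-methoxychroman-4-one
Conditions: Rh2(BSP)4 [dirhodium tetrakis(N-benzenesulfonylprolinate)] (2 mol %, enantiomer chosen for the 2S configuration), CH2Cl2, 0 °C to rt, slow addition of 13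
Reagents that add atoms: none
Why: Rh2(BSP)4 decomposes 13 with loss of N2 to an electrophilic rhodium-bound carbene at C3, which engages the C2–H bond of the ortho benzylic ether in a concerted, asynchronous three-centre insertion (hydride-like transfer of H to C3 with C2–C3 bond formation) and releases the catalyst. The closest known reaction type is the dirhodium carboxylate-catalysed intramolecular C–H insertion of ortho-alkoxyaryl α-diazoketones to 2-substituted chroman-4-ones, including its enantioselective variants with chiral N-arylsulfonylprolinate ligands. Ring C (O1, C2, C3, C4, C4a, C8a) closes as a six-membered ring by 1,6-insertion through a chair-like transition state. The only new stereocentre, C2, is under catalyst control: insertion is stereoretentive at carbon, the chiral carboxylate wall selects the pro-S hydrogen of the C2 methylene, and this gives (2S). The step needs site selectivity for C2–H over ylide formation at O1 with 1,2-benzyl shift and over insertion into the OCH3 group; the substrate should secure it because C2–H is the most hydridic bond within reach (α to O1, benzylic, para-benzyloxy-activated), the methoxy C–H bonds are primary and unactivated, O1 is a weakly donating aryl ether oxygen, and bulky carboxylate ligands in a non-coordinating solvent favour insertion over ylide chemistry. Slow addition keeps the carbene from reacting intermolecularly with the flavone carbonyl or the benzyl ethers.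

Step 11
Reactants: 14 (2S)-7-(benzyloxy)-2-[4-(benzyloxy)-3-(5,7,4'-tri-O-benzylapigenin-6-yl)phenyl]-5-methoxychroman-4-one
Product: 15 (2S)-7-hydroxy-2-[4-hydroxy-3-(apigenin-6-yl)phenyl]-5-methoxychroman-4-one (target)
Conditions: H2 (1 atm), 10% Pd/C, THF–MeOH, rt
Reagents that add atoms: none
Why: hydrogenolysis of the five aryl benzyl ethers under neutral conditions, which should leave the flavone C2''=C3'' bond, the 5-methoxy group and the base-sensitive C2 stereocentre intact.

**Compound list**

1 | apigenin | O=c1cc(-c2ccc(O)cc2)oc2cc(O)cc(O)c12 | starting material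
2 | 7,4'-di-O-benzylapigenin | O=c1cc(-c2ccc(OCc3ccccc3)cc2)oc2cc(OCc3ccccc3)cc(O)c12 | intermediate
3 | 7,4'-di-O-benzyl-6-iodoapigenin | O=c1cc(-c2ccc(OCc3ccccc3)cc2)oc2cc(OCc3ccccc3)c(I)c(O)c12 | intermediate
4 | 5,7,4'-tri-O-benzyl-6-iodoapigenin | O=c1cc(-c2ccc(OCc3ccccc3)cc2)oc2cc(OCc3ccccc3)c(I)c(OCc3ccccc3)c12 | intermediate
5 | 4-(benzyloxy)-3-bromobenzaldehyde | O=Cc1ccc(OCc2ccccc2)c(Br)c1 | starting material
6 | 4-(benzyloxy)-3-(4,4,5,5-tetramethyl-1,3,2-dioxaborolan-2-yl)benzaldehyde | O=Cc1ccc(OCc2ccccc2)c(B2OC(C)(C)C(C)(C)O2)c1 | intermediate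
7 | 4-(benzyloxy)-3-(5,7,4'-tri-O-benzylapigenin-6-yl)benzaldehyde | O=Cc1ccc(OCc2ccccc2)c(-c2c(OCc3ccccc3)cc3oc(-c4ccc(OCc5ccccc5)cc4)cc(=O)c3c2OCc2ccccc2)c1 | intermediate
8 | [4-(benzyloxy)-3-(5,7,4'-tri-O-benzylapigenin-6-yl)phenyl]methanol | OCc1ccc(OCc2ccccc2)c(-c2c(OCc3ccccc3)cc3oc(-c4ccc(OCc5ccccc5)cc4)cc(=O)c3c2OCc2ccccc2)c1 | intermediate
9 | 2',4'-dihydroxy-6'-methoxyacetophenone | CC(=O)c1c(O)cc(O)cc1OC | starting material
10 | 4'-(benzyloxy)-2'-hydroxy-6'-methoxyacetophenone | CC(=O)c1c(O)cc(OCc2ccccc2)cc1OC | intermediate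
11 | 1-{4-(benzyloxy)-2-methoxy-6-[4-(benzyloxy)-3-(5,7,4'-tri-O-benzylapigenin-6-yl)benzyloxy]phenyl}ethanone | CC(=O)c1c(OC)cc(OCc2ccccc2)cc1OCc1ccc(OCc2ccccc2)c(-c2c(OCc3ccccc3)cc3oc(-c4ccc(OCc5ccccc5)cc4)cc(=O)c3c2OCc2ccccc2)c1 | intermediate
12 | 4,4,4-trifluoro-1-{4-(benzyloxy)-2-methoxy-6-[4-(benzyloxy)-3-(5,7,4'-tri-O-benzylapigenin-6-yl)benzyloxy]phenyl}butane-1,3-dione (α-trifluoroacetyl ketone) | O=C(CC(=O)C(F)(F)F)c1c(OC)cc(OCc2ccccc2)cc1OCc1ccc(OCc2ccccc2)c(-c2c(OCc3ccccc3)cc3oc(-c4ccc(OCc5ccccc5)cc4)cc(=O)c3c2OCc2ccccc2)c1 | intermediate (not isolated)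
13 | 2-diazo-1-{4-(benzyloxy)-2-methoxy-6-[4-(benzyloxy)-3-(5,7,4'-tri-O-benzylapigenin-6-yl)benzyloxy]phenyl}ethanone | [N-]=[N+]=CC(=O)c1c(OC)cc(OCc2ccccc2)cc1OCc1ccc(OCc2ccccc2)c(-c2c(OCc3ccccc3)cc3oc(-c4ccc(OCc5ccccc5)cc4)cc(=O)c3c2OCc2ccccc2)c1 | intermediate
14 | (2S)-7-(benzyloxy)-2-[4-(benzyloxy)-3-(5,7,4'-tri-O-benzylapigenin-6-yl)phenyl]-5-methoxychroman-4-one | COc1cc(OCc2ccccc2)cc2c1C(=O)C[C@@H](c1ccc(OCc3ccccc3)c(-c3c(OCc4ccccc4)cc4oc(-c5ccc(OCc6ccccc6)cc5)cc(=O)c4c3OCc3ccccc3)c1)O2 | intermediate
15 | (2S)-7-hydroxy-2-[4-hydroxy-3-(apigenin-6-yl)phenyl]-5-methoxychroman-4-one | COc1cc(O)cc2c1C(=O)C[C@@H](c1ccc(O)c(-c3c(O)cc4oc(-c5ccc(O)cc5)cc(=O)c4c3O)c1)O2 | target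

**Step count.** Total: 11 steps. Longest linear sequence: 9 steps (1 → 15 through steps 1, 2, 3, 5, 6, 8, 9, 10, 11).

**Steps most likely to fail**

Step 10. The carbene may be intercepted by the lone pair of O1 (five-membered oxonium ylide, then 1,2-shift of the benzylic group to a benzofuran-3-one) faster than it inserts into C2–H, or the catalyst may discriminate the two C2 hydrogens poorly. The fallback gives up the C–C closure of ring C and closes O1–C2 instead by organocatalytic oxa-Michael addition; it sets out from 10 and 7 and returns at 14. The dianion of 10 (LiHMDS, THF, −78 °C) is C-acylated with di-tert-butyl dicarbonate to give tert-butyl 3-[4-(benzyloxy)-2-hydroxy-6-methoxyphenyl]-3-oxopropanoate F1. Knoevenagel condensation of F1 with 7 (piperidine/AcOH cat., toluene, 4 Å molecular sieves) should give the alkylidene β-ketoester F2. A cinchona-derived bifunctional thiourea (10 mol %, toluene, −25 °C; the quinine or quinidine series chosen to give 2S) should promote enantioselective conjugate addition of the phenol to give tert-butyl (2S)-4-oxochroman-3-carboxylate F3. Warming F3 with p-TsOH in toluene at 80 °C should cleave the tert-butyl ester and decarboxylate to 14.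

Step 9. Kinetic enolisation and trifluoroacetylation of the twisted, di-ortho-substituted aryl methyl ketone may be incomplete, and the strong base may attack or metalate the flavone unit. The fallback activates the methyl group without strong base; it sets out from 11 and returns at 13. Heating 11 with N,N-dimethylformamide dimethyl acetal (toluene, 110 °C) should give the (E)-enaminone F4. Treating F4 with tosyl azide (1,4-dioxane, rt) should transfer the diazo group by dipolar cycloaddition and cycloreversion, expelling N,N-dimethyl-N'-tosylformamidine and giving 13.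

Step 5. Protodeboronation of the ortho-alkoxy arylboronate may outpace a slow transmetalation onto the hindered di-ortho-substituted arylpalladium iodide. The fallback replaces boron by tin; it sets out from 5 and 4 and returns at 7. Stannylation of 5 with hexabutylditin (Pd(PPh3)4, toluene, 110 °C) should give 4-(benzyloxy)-3-(tributylstannyl)benzaldehyde F5. Stille coupling of F5 with 4 under copper and fluoride promotion (Pd(PPh3)4, CuI, CsF, DMF, 50 °C) should give 7 without a protodemetalation-prone boronate.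

**Further compounds**

F1 | step 10 | tert-butyl 3-[4-(benzyloxy)-2-hydroxy-6-methoxyphenyl]-3-oxopropanoate | CC(C)(C)OC(=O)CC(=O)c1c(O)cc(OCc2ccccc2)cc1OC
F2 | step 10 | tert-butyl 2-[4-(benzyloxy)-2-hydroxy-6-methoxybenzoyl]-3-[4-(benzyloxy)-3-(5,7,4'-tri-O-benzylapigenin-6-yl)phenyl]prop-2-enoate (alkene geometry not fixed) | CC(C)(C)OC(=O)C(=Cc1ccc(OCc2ccccc2)c(-c2c(OCc3ccccc3)cc3oc(-c4ccc(OCc5ccccc5)cc4)cc(=O)c3c2OCc2ccccc2)c1)C(=O)c1c(O)cc(OCc2ccccc2)cc1OC
F3 | step 10 | tert-butyl (2S)-7-(benzyloxy)-2-[4-(benzyloxy)-3-(5,7,4'-tri-O-benzylapigenin-6-yl)phenyl]-5-methoxy-4-oxochroman-3-carboxylate (C3 epimers) | COc1cc(OCc2ccccc2)cc2c1C(=O)C(C(=O)OC(C)(C)C)[C@@H](c1ccc(OCc3ccccc3)c(-c3c(OCc4ccccc4)cc4oc(-c5ccc(OCc6ccccc6)cc5)cc(=O)c4c3OCc3ccccc3)c1)O2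
F4 | step 9 | (E)-3-(dimethylamino)-1-{4-(benzyloxy)-2-methoxy-6-[4-(benzyloxy)-3-(5,7,4'-tri-O-benzylapigenin-6-yl)benzyloxy]phenyl}prop-2-en-1-one | CN(C)/C=C/C(=O)c1c(OC)cc(OCc2ccccc2)cc1OCc1ccc(OCc2ccccc2)c(-c2c(OCc3ccccc3)cc3oc(-c4ccc(OCc5ccccc5)cc4)cc(=O)c3c2OCc2ccccc2)c1
F5 | step 5 | 4-(benzyloxy)-3-(tributylstannyl)benzaldehyde | O=Cc1ccc(OCc2ccccc2)c([Sn](CCCC)(CCCC)CCCC)c1
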